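## Retrosynthetic overview

Numbering used throughout: C1 is the stereocentre; the ring runs C1–C14 with C3=C4 (C4 carries CH2OH), C7=C8 and C11=C12.

1. The only ring (14-membered) is closed last, at C9–C10, by intramolecular alkylation of a C10 allylic phenyl sulfone carbanion with a C9 allylic bromide; desulfonylation and desilylation finish the synthesis.
2. The open chain comes from a Still–Gennari olefination (C3=C4, ester cis to C2) of a C3 aldehyde with a C4–C9 phosphonate, and a Negishi coupling (C12–C13) of a C13 alkylzinc with a (Z)-3-iodobut-2-enyl silyl ether.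
3. The aldehyde arm and the alkylzinc arm are the two ends of one (R)-4-alkenyl δ-lactone; its stereocentre (C1) is set by lipase-catalysed enantiotopos-selective hydrolysis of a prochiral diethyl 3-alkenylglutarate.
4. That diester is assembled from allyl acetoacetate, prenyl bromide and ethyl bromoacetate (dianion alkylation, double alkylation, deallylative decarboxylation, Wittig methylenation).

Assumption: the lipase shows the same enantiotopic preference on the 3-(alk-1-en-2-yl)glutarate as on 3-aryl- and 3-alkylglutarate diesters and gives the (S)-half-ester; the sense and ee are confirmed on the first batch by chiral HPLC of the derived lactone.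

## Route

Step 1
Reactants: 1 allyl acetoacetate; 2 prenyl bromide
Product: 3 allyl 7-methyl-3-oxooct-6-enoate
Conditions: NaH, THF, 0 °C; n-BuLi, 0 °C; then 2, 0 °C → rt
Reagents that add atoms: none
Why: Weiler dianion alkylation; the more basic terminal carbanion of the acetoacetate dianion is alkylated by the allylic bromide (SN2), and no stereocentre is formed.

Step 2
Reactants: 3; 4 ethyl bromoacetate (2.4 equiv)
Product: 6 allyl 2,2-bis(2-ethoxy-2-oxoethyl)-7-methyl-3-oxooct-6-enoate, via mono-alkylated keto diester 5 (not isolated)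
Conditions: NaH (1.15 equiv), 4 (1.2 equiv), THF–DMF, 0 °C → rt; then NaH (1.15 equiv), 4 (1.2 equiv), rt → 40 °C
Reagents that add atoms: none
Why: Twofold C-alkylation of the β-keto ester (acetoacetic ester synthesis) installs two identical acetate arms; the transient racemic centre of 5 disappears in the symmetrical product 6.

Step 3
Reactants: 6
Product: 8 diethyl 3-(5-methylhex-4-enoyl)pentanedioate, via β-keto acid 7 (not isolated)
Conditions: Pd(OAc)2 (2 mol %), PPh3, HCO2H, Et3N, THF, rt → 40 °C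
Reagents that add atoms: none
Why: Tsuji palladium-catalysed deallylation by formate hydrogenolysis, followed by spontaneous decarboxylation of the β-keto acid, is neutral and leaves the ethyl esters and the trisubstituted alkene untouched.

Step 4
Reactants: 8
Product: 9 diethyl 3-(6-methylhepta-1,5-dien-2-yl)pentanedioate
Conditions: Ph3PCH3Br, KOtBu, THF, 0 °C → rt
Reagents that add atoms: methyltriphenylphosphonium bromide, C[P+](c1ccccc1)(c1ccccc1)c1ccccc1.[Br-]
Why: Wittig methylenation of a γ-keto ester (levulinate-type precedent) puts the 1,1-disubstituted alkene in place while the adjacent carbon is still prochiral, so epimerisation cannot arise.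

Step 5
Reactants: 9
Product: 10 (3S)-5-ethoxy-3-(6-methylhepta-1,5-dien-2-yl)-5-oxopentanoic acid
Conditions: lipase (immobilized Candida antarctica lipase B), phosphate buffer pH 7.5 / 10 % acetone, 35 °C, pH-stat with 1 M NaOH (1.0 equiv); then HCl to pH 3, extraction
Reagents that add atoms: water, O
Why: Enantiotopos-selective enzymatic ester hydrolysis (desymmetrization of a prochiral glutarate by a serine hydrolase) sets C1 by asymmetric biocatalysis; the half-ester anion is not hydrolysed further.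

Step 6
Reactants: 10
Product: 12 (4R)-4-(6-methylhepta-1,5-dien-2-yl)oxan-2-one, via hydroxy acid 11 (not isolated)
Conditions: LiOH (1.0 equiv), THF–H2O, then dry; LiBH4, THF, 0 °C → rt; 1 M HCl, rt
Reagents that add atoms: none
Why: Chemoselective LiBH4 reduction of the ester in the presence of the lithium carboxylate, then acid-induced δ-lactonization, differentiates the two arms without touching the stereocentre (its descriptor changes only through CIP priorities).

Step 7
Reactants: 13 but-2-yn-1-ol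
Product: 15 (2Z)-3-iodobut-2-en-1-ol, via cyclic alkenylaluminate 14 (not isolated)
Conditions: NaAlH2(OCH2CH2OMe)2, THF, 0 °C → rt; then I2, –78 °C → 0 °C
Reagents that add atoms: iodine, II
Why: Alkoxide-directed trans-hydroalumination of the propargylic alcohol followed by iodinolysis with retention gives the (Z)-vinyl iodide only.

Step 8
Reactants: 15
Product: 16 tert-butyl{[(2Z)-3-iodobut-2-en-1-yl]oxy}dimethylsilane
Conditions: TBSCl, imidazole, CH2Cl2, 0 °C → rt
Reagents that add atoms: tert-butyldimethylsilyl chloride, CC(C)(C)[Si](C)(C)Cl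
Why: Standard silylation of a primary alcohol; it removes the acidic OH before the organozinc coupling.

Step 9
Reactants: 12
Product: 17 (3R)-5-hydroxy-N-methoxy-N-methyl-3-(6-methylhepta-1,5-dien-2-yl)pentanamide
Conditions: MeNH(OMe)·HCl, AlMe3, CH2Cl2, 0 °C → rt; Rochelle salt work-up
Reagents that add atoms: N,O-dimethylhydroxylamine hydrochloride, CNOC.Cl
Why: Weinreb aminolysis of the lactone with the aluminium amide opens the ring, giving a latent aldehyde (C3) and a free primary alcohol (C13).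

Step 10
Reactants: 17
Product: 18 (3S)-5-iodo-N-methoxy-N-methyl-3-(6-methylhepta-1,5-dien-2-yl)pentanamide (same spatial arrangement; the descriptor changes by CIP priority)
Conditions: I2, PPh3, imidazole, CH2Cl2, 0 °C → rt
Reagents that add atoms: iodine, II
Why: Appel-type (Garegg–Samuelsson) iodination of the primary alcohol by SN2 displacement of the alkoxyphosphonium; used at once to prevent relactonization of 17.

Step 11
Reactants: 18; 16 (1.2 equiv)
Product: 20 (3R,6Z)-8-[(tert-butyldimethylsilyl)oxy]-N-methoxy-N,6-dimethyl-3-(6-methylhepta-1,5-dien-2-yl)oct-6-enamide, via alkylzinc iodide 19 (not isolated)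
Conditions: Zn dust (activated with BrCH2CH2Br, Me3SiCl), LiCl, THF, 40 °C; then 16, Pd(PPh3)4 (5 mol %), THF, rt → 40 °C
Reagents that add atoms: none
Why: Zinc insertion into the primary iodide and Negishi sp3–sp2 cross-coupling form C12–C13 with retention of the (Z)-geometry; the Weinreb amide is inert to the organozinc.

Step 12
Reactants: 20
Product: 21 (3R,6Z)-8-hydroxy-N-methoxy-N,6-dimethyl-3-(6-methylhepta-1,5-dien-2-yl)oct-6-enamide
Conditions: Bu4NF, THF, 0 °C → rt
Reagents that add atoms: none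
Why: Fluoride-induced desilylation frees the C10 allylic alcohol.

Step 13
Reactants: 21
Product: 22 (3R,6Z)-8-chloro-N-methoxy-N,6-dimethyl-3-(6-methylhepta-1,5-dien-2-yl)oct-6-enamide
Conditions: NCS, Me2S, CH2Cl2, –20 → 0 °C
Reagents that add atoms: N-chlorosuccinimide, O=C1CCC(=O)N1Cl
Why: Corey–Kim chlorination turns the primary allylic alcohol into the chloride by SN2 without allylic transposition or loss of (Z)-geometry.

Step 14
Reactants: 22
Product: 23 (3R,6Z)-N-methoxy-N,6-dimethyl-3-(6-methylhepta-1,5-dien-2-yl)-8-(phenylsulfonyl)oct-6-enamide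
Conditions: PhSO2Na, Bu4NI (cat.), DMF, rt
Reagents that add atoms: sodium benzenesulfinate, [Na+].[O-]S(=O)c1ccccc1
Why: S-alkylation of the sulfinate (SN2 at the primary allylic carbon) installs the carbanion-stabilizing group at C10.

Step 15
Reactants: 23
Product: 24 (3R,6Z)-6-methyl-3-(6-methylhepta-1,5-dien-2-yl)-8-(phenylsulfonyl)oct-6-enal
Conditions: iBu2AlH, THF, –78 °C; Rochelle salt work-up
Reagents that add atoms: none
Why: Weinreb amide reduction stops at the aldehyde through the chelated tetrahedral intermediate; the stereocentre is β to the carbonyl and cannot epimerise.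

Step 16
Reactants: 25 3-[(tert-butyldimethylsilyl)oxy]propanal; 26 ethyl 2-(triphenyl-λ5-phosphanylidene)propanoate
Product: 27 ethyl (2E)-5-[(tert-butyldimethylsilyl)oxy]-2-methylpent-2-enoate
Conditions: CH2Cl2, rt
Reagents that add atoms: none
Why: Wittig reaction of a stabilized ylide gives the (E)-trisubstituted enoate (the C7=C8 geometry) under thermodynamic control.

Step 17
Reactants: 27
Product: 28 (2E)-5-[(tert-butyldimethylsilyl)oxy]-2-methylpent-2-en-1-ol
Conditions: iBu2AlH, CH2Cl2, –78 °C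
Reagents that add atoms: none
Why: 1,2-Reduction of the enoate with the aluminium hydride gives the allylic alcohol without touching the alkene.

Step 18
Reactants: 28
Product: 29 tert-butyl({(3E)-5-[(4-methoxybenzyl)oxy]-4-methylpent-3-en-1-yl}oxy)dimethylsilane
Conditions: NaH, PMBCl, Bu4NI (cat.), THF–DMF, 0 °C → rt
Reagents that add atoms: 4-methoxybenzyl chloride, COc1ccc(CCl)cc1
Why: Williamson etherification protects the C9 oxygen with a group orthogonal to the silyl ethers used later.

Step 19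
Reactants: 29
Product: 30 (3E)-5-[(4-methoxybenzyl)oxy]-4-methylpent-3-en-1-ol
Conditions: Bu4NF, THF, rt
Reagents that add atoms: none
Why: Fluoride desilylation frees the C5 alcohol selectively.

Step 20
Reactants: 30
Product: 31 1-({[(2E)-5-iodo-2-methylpent-2-en-1-yl]oxy}methyl)-4-methoxybenzene
Conditions: I2, PPh3, imidazole, CH2Cl2, 0 °C
Reagents that add atoms: iodine, II
Why: Appel-type iodination gives the primary homoallylic iodide.

Step 21
Reactants: 31; 32 methyl [bis(2,2,2-trifluoroethoxy)phosphoryl]acetate (1.5 equiv)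
Product: 33 methyl (5E)-2-[bis(2,2,2-trifluoroethoxy)phosphoryl]-7-[(4-methoxybenzyl)oxy]-6-methylhept-5-enoate (racemic at C2)
Conditions: NaH, DMF, 0 °C → rt
Reagents that add atoms: none
Why: SN2 C-alkylation of the soft phosphonoacetate anion; the new centre is racemic and is destroyed in the olefination.

Step 22
Reactants: 24; 33
Product: 34 methyl (2Z,5R,8Z)-2-{(3E)-5-[(4-methoxybenzyl)oxy]-4-methylpent-3-en-1-yl}-8-methyl-5-(6-methylhepta-1,5-dien-2-yl)-10-(phenylsulfonyl)deca-2,8-dienoate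
Conditions: 33, KN(SiMe3)2, 18-crown-6, THF, –78 °C; then 24, –78 °C
Reagents that add atoms: none
Why: Still–Gennari modification of the Horner–Wadsworth–Emmons reaction; fast irreversible elimination from the trifluoroethyl phosphonate adduct places the ester cis to C2 (Z-enoate).

Step 23
Reactants: 34
Product: 35 (2Z,5R,8Z)-2-{(3E)-5-[(4-methoxybenzyl)oxy]-4-methylpent-3-en-1-yl}-8-methyl-5-(6-methylhepta-1,5-dien-2-yl)-10-(phenylsulfonyl)deca-2,8-dien-1-ol
Conditions: iBu2AlH, CH2Cl2, –78 °C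
Reagents that add atoms: none
Why: 1,2-Reduction of the enoate gives the C4 hydroxymethyl group with the alkene geometry retained; the sulfone is inert.

Step 24
Reactants: 35
Product: 36 tert-butyldimethylsilyl ether of 35
Conditions: TBSCl, imidazole, DMF, rt
Reagents that add atoms: tert-butyldimethylsilyl chloride, CC(C)(C)[Si](C)(C)Cl
Why: Silylation masks the primary alcohol so that no alkoxide competes in the ring closure.

Step 25
Reactants: 36
Product: 37 (2Z,5R,8Z)-1-[(tert-butyldimethylsilyl)oxy]-2-[(3E)-5-hydroxy-4-methylpent-3-en-1-yl]-8-methyl-5-(6-methylhepta-1,5-dien-2-yl)-10-(phenylsulfonyl)deca-2,8-diene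
Conditions: DDQ, CH2Cl2 / pH 7 buffer, 0 °C
Reagents that add atoms: none
Why: Oxidative cleavage of the 4-methoxybenzyl ether by hydride abstraction frees the C9 alcohol; the silyl ether and sulfone survive.

Step 26
Reactants: 37
Product: 38 (2Z,5R,8Z)-2-[(3E)-5-bromo-4-methylpent-3-en-1-yl]-1-[(tert-butyldimethylsilyl)oxy]-8-methyl-5-(6-methylhepta-1,5-dien-2-yl)-10-(phenylsulfonyl)deca-2,8-diene
Conditions: CBr4, PPh3, CH2Cl2, –20 → 0 °C
Reagents that add atoms: carbon tetrabromide, BrC(Br)(Br)Br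
Why: Appel bromination gives the primary (E)-allylic bromide under neutral conditions.

Step 27
Reactants: 38
Product: 39 tert-butyl{[(1Z,4R,7Z,11E)-7,11-dimethyl-4-(6-methylhepta-1,5-dien-2-yl)-9-(phenylsulfonyl)cyclotetradeca-1,7,11-trien-1-yl]methoxy}dimethylsilane (both epimers at the sulfone carbon)
Conditions: KN(SiMe3)2, THF, syringe-pump addition of 38 to 2 mM, –78 → 0 °C
Reagents that add atoms: none
Why: Intramolecular α-alkylation of the allylic sulfone carbanion by the allylic bromide (Biellmann-type macrocyclization) under high dilution forms C9–C10; the new sulfone-bearing centre forms unselectively and is removed in the next step.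

Step 28
Reactants: 39
Product: 40 tert-butyl{[(1Z,4R,7Z,11E)-7,11-dimethyl-4-(6-methylhepta-1,5-dien-2-yl)cyclotetradeca-1,7,11-trien-1-yl]methoxy}dimethylsilane
Conditions: PdCl2[Ph2P(CH2)3PPh2] (10 mol %), LiBHEt3, THF, 0 °C → rt
Reagents that add atoms: none
Why: Palladium-catalysed reductive desulfonylation; hydride attacks the less substituted terminus (C10) of the allyl–palladium intermediate, so the C11=C12 alkene keeps its position and (Z)-geometry.

Step 29
Reactants: 40
Product: 41 [(1Z,4R,7Z,11E)-7,11-dimethyl-4-(6-methylhepta-1,5-dien-2-yl)cyclotetradeca-1,7,11-trien-1-yl]methanol (target)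
Conditions: Bu4NF, THF, rt
Reagents that add atoms: none
Why: Fluoride desilylation releases the allylic alcohol under conditions harmless to the skipped triene.

## Compound list

1 | allyl acetoacetate | C=CCOC(=O)CC(C)=O | starting material
2 | prenyl bromide (1-bromo-3-methylbut-2-ene) | CC(C)=CCBr | starting material
3 | allyl 7-methyl-3-oxooct-6-enoate | C=CCOC(=O)CC(=O)CCC=C(C)C | intermediate
4 | ethyl bromoacetate | CCOC(=O)CBr | starting material
5 | allyl 2-(2-ethoxy-2-oxoethyl)-7-methyl-3-oxooct-6-enoate (racemic, not isolated) | C=CCOC(=O)C(CC(=O)OCC)C(=O)CCC=C(C)C | intermediate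
6 | allyl 2,2-bis(2-ethoxy-2-oxoethyl)-7-methyl-3-oxooct-6-enoate | C=CCOC(=O)C(CC(=O)OCC)(CC(=O)OCC)C(=O)CCC=C(C)C | intermediate
7 | 2,2-bis(2-ethoxy-2-oxoethyl)-7-methyl-3-oxooct-6-enoic acid (not isolated) | OC(=O)C(CC(=O)OCC)(CC(=O)OCC)C(=O)CCC=C(C)C | intermediate
8 | diethyl 3-(5-methylhex-4-enoyl)pentanedioate | CCOC(=O)CC(CC(=O)OCC)C(=O)CCC=C(C)C | intermediate
9 | diethyl 3-(6-methylhepta-1,5-dien-2-yl)pentanedioate | CCOC(=O)CC(CC(=O)OCC)C(=C)CCC=C(C)C | intermediate
10 | (3S)-5-ethoxy-3-(6-methylhepta-1,5-dien-2-yl)-5-oxopentanoic acid | C=C(CCC=C(C)C)[C@H](CC(=O)OCC)CC(=O)O | intermediate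
11 | (3R)-5-hydroxy-3-(6-methylhepta-1,5-dien-2-yl)pentanoic acid (not isolated) | C=C(CCC=C(C)C)[C@H](CCO)CC(=O)O | intermediate
12 | (4R)-4-(6-methylhepta-1,5-dien-2-yl)oxan-2-one | C=C(CCC=C(C)C)[C@H]1CC(=O)OCC1 | intermediate
13 | but-2-yn-1-ol | CC#CCO | starting material
14 | sodium 2,2-bis(2-methoxyethoxy)-3-methyl-2,5-dihydro-1,2-oxaaluminol-2-uide (cyclic alkenylaluminate, not isolated) | CC1=CCO[Al-]1(OCCOC)OCCOC.[Na+] | intermediate
15 | (2Z)-3-iodobut-2-en-1-ol | C/C(I)=C/CO | intermediate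
16 | tert-butyl{[(2Z)-3-iodobut-2-en-1-yl]oxy}dimethylsilane | C/C(I)=C/CO[Si](C)(C)C(C)(C)C | intermediate
17 | (3R)-5-hydroxy-N-methoxy-N-methyl-3-(6-methylhepta-1,5-dien-2-yl)pentanamide | C=C(CCC=C(C)C)[C@H](CCO)CC(=O)N(C)OC | intermediate
18 | (3S)-5-iodo-N-methoxy-N-methyl-3-(6-methylhepta-1,5-dien-2-yl)pentanamide | C=C(CCC=C(C)C)[C@H](CCI)CC(=O)N(C)OC | intermediate
19 | alkylzinc iodide from 18 (C–I replaced by C–ZnI, not isolated) | C=C(CCC=C(C)C)[C@H](CC[Zn]I)CC(=O)N(C)OC | intermediate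
20 | (3R,6Z)-8-[(tert-butyldimethylsilyl)oxy]-N-methoxy-N,6-dimethyl-3-(6-methylhepta-1,5-dien-2-yl)oct-6-enamide | C=C(CCC=C(C)C)[C@H](CC/C(C)=C\CO[Si](C)(C)C(C)(C)C)CC(=O)N(C)OC | intermediate
21 | (3R,6Z)-8-hydroxy-N-methoxy-N,6-dimethyl-3-(6-methylhepta-1,5-dien-2-yl)oct-6-enamide | C=C(CCC=C(C)C)[C@H](CC/C(C)=C\CO)CC(=O)N(C)OC | intermediate
22 | (3R,6Z)-8-chloro-N-methoxy-N,6-dimethyl-3-(6-methylhepta-1,5-dien-2-yl)oct-6-enamide | C=C(CCC=C(C)C)[C@H](CC/C(C)=C\CCl)CC(=O)N(C)OC | intermediate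
23 | (3R,6Z)-N-methoxy-N,6-dimethyl-3-(6-methylhepta-1,5-dien-2-yl)-8-(phenylsulfonyl)oct-6-enamide | C=C(CCC=C(C)C)[C@H](CC/C(C)=C\CS(=O)(=O)c1ccccc1)CC(=O)N(C)OC | intermediate
24 | (3R,6Z)-6-methyl-3-(6-methylhepta-1,5-dien-2-yl)-8-(phenylsulfonyl)oct-6-enal | C=C(CCC=C(C)C)[C@H](CC/C(C)=C\CS(=O)(=O)c1ccccc1)CC=O | intermediate
25 | 3-[(tert-butyldimethylsilyl)oxy]propanal | O=CCCO[Si](C)(C)C(C)(C)C | starting material
26 | ethyl 2-(triphenyl-λ5-phosphanylidene)propanoate | CCOC(=O)C(C)=P(c1ccccc1)(c1ccccc1)c1ccccc1 | starting material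
27 | ethyl (2E)-5-[(tert-butyldimethylsilyl)oxy]-2-methylpent-2-enoate | CCOC(=O)/C(C)=C/CCO[Si](C)(C)C(C)(C)C | intermediate
28 | (2E)-5-[(tert-butyldimethylsilyl)oxy]-2-methylpent-2-en-1-ol | OC/C(C)=C/CCO[Si](C)(C)C(C)(C)C | intermediate
29 | tert-butyl({(3E)-5-[(4-methoxybenzyl)oxy]-4-methylpent-3-en-1-yl}oxy)dimethylsilane | COc1ccc(COC/C(C)=C/CCO[Si](C)(C)C(C)(C)C)cc1 | intermediate
30 | (3E)-5-[(4-methoxybenzyl)oxy]-4-methylpent-3-en-1-ol | COc1ccc(COC/C(C)=C/CCO)cc1 | intermediate
31 | 1-({[(2E)-5-iodo-2-methylpent-2-en-1-yl]oxy}methyl)-4-methoxybenzene | COc1ccc(COC/C(C)=C/CCI)cc1 | intermediate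
32 | methyl [bis(2,2,2-trifluoroethoxy)phosphoryl]acetate | COC(=O)CP(=O)(OCC(F)(F)F)OCC(F)(F)F | starting material
33 | methyl (5E)-2-[bis(2,2,2-trifluoroethoxy)phosphoryl]-7-[(4-methoxybenzyl)oxy]-6-methylhept-5-enoate (racemic at C2) | COC(=O)C(CC/C=C(\C)COCc1ccc(OC)cc1)P(=O)(OCC(F)(F)F)OCC(F)(F)F | intermediate
34 | methyl (2Z,5R,8Z)-2-{(3E)-5-[(4-methoxybenzyl)oxy]-4-methylpent-3-en-1-yl}-8-methyl-5-(6-methylhepta-1,5-dien-2-yl)-10-(phenylsulfonyl)deca-2,8-dienoate | C=C(CCC=C(C)C)[C@H](CC/C(C)=C\CS(=O)(=O)c1ccccc1)C/C=C(/CC/C=C(\C)COCc1ccc(OC)cc1)C(=O)OC | intermediate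
35 | (2Z,5R,8Z)-2-{(3E)-5-[(4-methoxybenzyl)oxy]-4-methylpent-3-en-1-yl}-8-methyl-5-(6-methylhepta-1,5-dien-2-yl)-10-(phenylsulfonyl)deca-2,8-dien-1-ol | C=C(CCC=C(C)C)[C@H](CC/C(C)=C\CS(=O)(=O)c1ccccc1)C/C=C(/CC/C=C(\C)COCc1ccc(OC)cc1)CO | intermediate
36 | tert-butyldimethylsilyl ether of 35 | C=C(CCC=C(C)C)[C@H](CC/C(C)=C\CS(=O)(=O)c1ccccc1)C/C=C(/CC/C=C(\C)COCc1ccc(OC)cc1)CO[Si](C)(C)C(C)(C)C | intermediate
37 | (2Z,5R,8Z)-1-[(tert-butyldimethylsilyl)oxy]-2-[(3E)-5-hydroxy-4-methylpent-3-en-1-yl]-8-methyl-5-(6-methylhepta-1,5-dien-2-yl)-10-(phenylsulfonyl)deca-2,8-diene | C=C(CCC=C(C)C)[C@H](CC/C(C)=C\CS(=O)(=O)c1ccccc1)C/C=C(/CC/C=C(\C)CO)CO[Si](C)(C)C(C)(C)C | intermediate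
38 | (2Z,5R,8Z)-2-[(3E)-5-bromo-4-methylpent-3-en-1-yl]-1-[(tert-butyldimethylsilyl)oxy]-8-methyl-5-(6-methylhepta-1,5-dien-2-yl)-10-(phenylsulfonyl)deca-2,8-diene | C=C(CCC=C(C)C)[C@H](CC/C(C)=C\CS(=O)(=O)c1ccccc1)C/C=C(/CC/C=C(\C)CBr)CO[Si](C)(C)C(C)(C)C | intermediate
39 | tert-butyl{[(1Z,4R,7Z,11E)-7,11-dimethyl-4-(6-methylhepta-1,5-dien-2-yl)-9-(phenylsulfonyl)cyclotetradeca-1,7,11-trien-1-yl]methoxy}dimethylsilane (epimers at C9 of this name) | C=C(CCC=C(C)C)[C@H]1C/C=C(\CO[Si](C)(C)C(C)(C)C)CC/C=C(\C)CC(S(=O)(=O)c2ccccc2)/C=C(/C)CC1 | intermediate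
40 | tert-butyl{[(1Z,4R,7Z,11E)-7,11-dimethyl-4-(6-methylhepta-1,5-dien-2-yl)cyclotetradeca-1,7,11-trien-1-yl]methoxy}dimethylsilane | C=C(CCC=C(C)C)[C@H]1C/C=C(\CO[Si](C)(C)C(C)(C)C)CC/C=C(\C)CC/C=C(/C)CC1 | intermediate
41 | [(1Z,4R,7Z,11E)-7,11-dimethyl-4-(6-methylhepta-1,5-dien-2-yl)cyclotetradeca-1,7,11-trien-1-yl]methanol | C=C(CCC=C(C)C)[C@H]1C/C=C(\CO)CC/C=C(\C)CC/C=C(/C)CC1 | target

## Step count and risk

Total step count: 29. Longest linear sequence: 21 steps (steps 1–6, 9–15 and 22–29, from allyl acetoacetate); the vinyl iodide branch has 2 steps and the phosphonate branch 6.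

The three steps most likely to fail:

Step 5, the lipase desymmetrization. The enzyme's preference on an alkenyl-substituted glutarate is extrapolated from aryl and alkyl analogues, so the ee may be insufficient. The fallback sets out from 9 and comes back at 10. Diester 9 is saponified (LiOH, THF–H2O) to 3-(6-methylhepta-1,5-dien-2-yl)pentanedioic acid F1. F1 is closed with Ac2O at 80 °C to the cyclic anhydride 4-(6-methylhepta-1,5-dien-2-yl)oxane-2,6-dione F2. F2 is opened by enantiotopos-selective ethanolysis with the same class of enzyme (immobilized Candida antarctica lipase B, EtOH, tert-butyl methyl ether, rt), an irreversible acyl transfer in organic solvent that is well precedented for sp2-substituted glutaric anhydrides, to give 10.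

Step 22, the Still–Gennari olefination. The Z:E ratio with the α-branched, long-chain phosphonate 33 may be modest. The fallback sets out from 24 (and uses iodide 31) and comes back at 34. Aldehyde 24 is condensed with commercial methyl bromo[bis(2,2,2-trifluoroethoxy)phosphoryl]acetate (KOtBu, 18-crown-6, THF, –78 °C) to give methyl (2E,5R,8Z)-2-bromo-8-methyl-5-(6-methylhepta-1,5-dien-2-yl)-10-(phenylsulfonyl)deca-2,8-dienoate F3, in which the ester is already cis to C2. Iodide 31 is converted with Zn and LiCl in THF into {(3E)-5-[(4-methoxybenzyl)oxy]-4-methylpent-3-en-1-yl}zinc iodide F4. A stereoretentive Negishi coupling of F3 with F4 (Pd(PPh3)4, THF, rt) then forms the C4–C5 bond and delivers 34. The alkene geometry is thus fixed in a small, highly selective olefination and the chain is attached afterwards.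

Step 27, the macrocyclization. Oligomerization or elimination can compete with the 14-membered closure by a strongly basic carbanion. The fallback sets out from 36 and comes back at 39. The sulfone of 36 is C-acylated (LiN(SiMe3)2, 2.2 equiv, then ClCO2Me, THF, –78 °C) to the C10-methoxycarbonyl sulfone F5. Oxidative removal of the 4-methoxybenzyl group (DDQ) gives the C9 alcohol F6, which is converted with ClCO2Me and pyridine into the C9 allylic methyl carbonate F7. A Tsuji–Trost macrocyclization under neutral conditions (Pd(PPh3)4, Ph2PCH2CH2PPh2, THF, 2 mM, 40 °C) proceeds through the soft, doubly stabilized carbanion and an allylpalladium electrophile attacked at its less hindered terminus, and gives the macrocyclic C10 sulfonyl ester F8. Krapcho decarbomethoxylation (LiCl, wet DMSO, 120 °C) then returns 39.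

## Further compounds

F1 | step 5 | 3-(6-methylhepta-1,5-dien-2-yl)pentanedioic acid | OC(=O)CC(CC(=O)O)C(=C)CCC=C(C)C
F2 | step 5 | 4-(6-methylhepta-1,5-dien-2-yl)oxane-2,6-dione | C=C(CCC=C(C)C)C1CC(=O)OC(=O)C1
F3 | step 22 | methyl (2E,5R,8Z)-2-bromo-8-methyl-5-(6-methylhepta-1,5-dien-2-yl)-10-(phenylsulfonyl)deca-2,8-dienoate | C=C(CCC=C(C)C)[C@H](CC/C(C)=C\CS(=O)(=O)c1ccccc1)C/C=C(/Br)C(=O)OC
F4 | step 22 | {(3E)-5-[(4-methoxybenzyl)oxy]-4-methylpent-3-en-1-yl}zinc iodide | COc1ccc(COC/C(C)=C/CC[Zn]I)cc1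
F5 | step 27 | C10-methoxycarbonyl sulfone (36 with CO2Me on the sulfone-bearing carbon, both epimers) | C=C(CCC=C(C)C)[C@H](CC/C(C)=C\C(C(=O)OC)S(=O)(=O)c1ccccc1)C/C=C(/CC/C=C(\C)COCc1ccc(OC)cc1)CO[Si](C)(C)C(C)(C)C
F6 | step 27 | C9 alcohol (F5 without the 4-methoxybenzyl group) | C=C(CCC=C(C)C)[C@H](CC/C(C)=C\C(C(=O)OC)S(=O)(=O)c1ccccc1)C/C=C(/CC/C=C(\C)CO)CO[Si](C)(C)C(C)(C)C
F7 | step 27 | C9 allylic methyl carbonate of F6 | C=C(CCC=C(C)C)[C@H](CC/C(C)=C\C(C(=O)OC)S(=O)(=O)c1ccccc1)C/C=C(/CC/C=C(\C)COC(=O)OC)CO[Si](C)(C)C(C)(C)C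
F8 | step 27 | macrocyclic C10 sulfonyl ester (39 with CO2Me on the sulfone-bearing ring carbon) | C=C(CCC=C(C)C)[C@H]1C/C=C(\CO[Si](C)(C)C(C)(C)C)CC/C=C(\C)CC(C(=O)OC)(S(=O)(=O)c2ccccc2)/C=C(/C)CC1
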